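**Strategy.** The carboxyl carbon C17 on C8 and the side-chain carbon C11 on C9 sit on neighbouring atoms of ring B, so they are treated as the two ends of one C2 unit. A [2+2] photocycloaddition of vinylene carbonate to the C8=C9 bond of a ring-B C7 enone forms C8–C17 and C9–C11 together as a cyclobutane whose cis-diol is later cleaved; the C7 carbonyl ends as the C7=C8 alkene. The precursor is enantiopure 4,4,10-trimethyl-trans-decal-8-en-7-one, made by asymmetric allylation and annulation. After reduction at C7, glycol cleavage, acetonide differentiation, C9 equilibration, Wittig extension and oxidation complete the acid.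

Key step: step 9

**Conventions.** Labdane numbering is used for all bicyclic compounds: ring A is C1–C5 and C10, ring B is C5–C10, the gem-dimethyl group is on C4, a methyl on C10, C17 on C8, and the chain is C9–C11–C12–C13(CH3)–C14–O. α is the face opposite the C10 methyl.

**Assumption (step 2).** The sense of induction is taken from simple 2-alkylcyclohexanone enol carbonates, where the (S)-ligand gives the (S)-ketone. (R)-t-Bu-PHOX is therefore specified; the other ligand enantiomer would be used if the sense were reversed.

**Remarks on the chemistry.**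
- The cyclic carbonate of 17 is opened only after the C7 ketone has been reduced. With the ketone present, a free C17 alkoxide is β to the carbonyl and the strained ring would open by retro-aldol cleavage of C8–C17, or the C8 enolate would expel the C17 oxygen.
- C9 is equilibrated while C8 is still sp3 (step 13). In Δ7 systems that carry a carbonyl group on C8 (the polygodial pattern), base favours the 9α-formyl epimer, so the correction is not left to that stage.
- The C11 formyl group, next to the quaternary C10, is a sluggish electrophile. C17 is therefore kept at the alcohol level, tied to O7 as an acetonide, while C11 is olefinated.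
- Compounds 17–34 are drawn as single isomers (α-face cis-fused adduct, 7α-oxygen). Isomers at C7, C8, C11 or C17 would be carried along and converge at 35, where C7 and C8 are sp2.

## Route

Step 1
Reactants: 1 2,2,6-trimethylcyclohexan-1-one; 2 allyl chloroformate
Product: 4 allyl 2,6,6-trimethylcyclohex-1-en-1-yl carbonate, via lithium enolate 3 (not isolated)
Conditions: LiN(SiMe3)2, THF, 0 °C; then 2, −78 → 25 °C
Reagents that add atoms: none
Why: The ketone can enolise only toward C6, and the fully substituted, hindered lithium enolate is acylated on oxygen by the hard chloroformate (O-acylation of an enolate to an allyl enol carbonate); the C6 stereocentre of racemic 1 is erased.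

Step 2
Reactants: 4 allyl 2,6,6-trimethylcyclohex-1-en-1-yl carbonate
Product: 5 (R)-2-allyl-2,6,6-trimethylcyclohexan-1-one
Conditions: Pd2(dba)3 (2.5 mol %), (R)-t-Bu-PHOX (6.25 mol %), THF, 25 °C
Reagents that add atoms: none
Why: Decarboxylative asymmetric allylic alkylation (Tsuji allylation): zerovalent palladium ionises the allyl carbonate, CO2 is lost, and the resulting allylpalladium enolate forms the C–C bond inside the chiral PHOX pocket, which selects one enolate face and so sets the quaternary carbon C10 as R.

Step 3
Reactants: 5 (R)-2-allyl-2,6,6-trimethylcyclohexan-1-one; 6 isopropenylboronic acid pinacol ester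
Product: 7 (R)-2,6,6-trimethyl-2-[(Z)-3-(4,4,5,5-tetramethyl-1,3,2-dioxaborolan-2-yl)but-2-en-1-yl]cyclohexan-1-one
Conditions: second-generation Grubbs catalyst (5 mol %), 6 (3 equiv), CH2Cl2, 40 °C
Reagents that add atoms: none
Why: Olefin cross-metathesis of a terminal alkene with a 1,1-disubstituted alkenylboronate that does not homodimerise, driven by loss of ethylene, should give the trisubstituted alkenylboronate, whose geometry is of no consequence.

Step 4
Reactants: 7 alkenylboronate
Product: 8 (R)-2,6,6-trimethyl-2-(3-oxobutyl)cyclohexan-1-one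
Conditions: H2O2 (30 % aq), NaOH (aq), THF, 0 °C
Reagents that add atoms: hydrogen peroxide, OO
Why: Oxidation of the alkenyl C–B bond (boron-to-oxygen 1,2-shift in the hydroperoxide ate complex) gives an enol that tautomerises to the methyl ketone, while the ring ketone between two quaternary carbons is inert to alkaline peroxide at this temperature.

Step 5
Reactants: 8 (R)-2,6,6-trimethyl-2-(3-oxobutyl)cyclohexan-1-one
Product: 10 (R)-4,4,10-trimethyldecal-5-en-7-one, via ketol 9 (not isolated)
Conditions: KOH, xylenes, 110 °C, Dean–Stark trap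
Reagents that add atoms: none
Why: Intramolecular aldol condensation: only the methyl ketone can enolise, its methyl carbon (C6) adds to the ring carbonyl (C5) to close six-membered ring B, and azeotropic removal of water drives dehydration of the ketol to the C5=C6 enone.

Step 6
Reactants: 10 (R)-4,4,10-trimethyldecal-5-en-7-one
Product: 12 4,4,10-trimethyl-trans-decalin-7-one (5α-H; 10β-CH3), via lithium enolate 11 (not isolated)
Conditions: Li, NH3 (l), t-BuOH (1 equiv), THF, −78 °C; then NH4Cl
Reagents that add atoms: none
Why: Dissolving-metal (Birch-type) reduction of the enone: the C5 carbanion is protonated axially, anti to the axial C10 methyl, which should give the trans ring fusion (C5–H α), and the lithium enolate shields the carbonyl until the quench.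

Step 7
Reactants: 12 4,4,10-trimethyl-trans-decalin-7-one
Product: 14 7-(trimethylsilyloxy)-4,4,10-trimethyl-trans-decal-7-ene, via lithium enolate 13 (not isolated)
Conditions: LiN(i-Pr)2, THF, −78 °C; then Me3SiCl, −78 → 0 °C
Reagents that add atoms: chlorotrimethylsilane, C[Si](C)(C)Cl
Why: Kinetic enolisation with the bulky amide removes a C8 proton, the α-methylene remote from the C4 gem-dimethyl group, and O-silylation fixes the C7=C8 enol ether (regioselective silyl enol ether formation).

Step 8
Reactants: 14 silyl enol ether
Product: 15 4,4,10-trimethyl-trans-decal-8-en-7-one (5α-H; 10β-CH3)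
Conditions: Pd(OAc)2 (1.05 equiv), MeCN, 25 °C
Reagents that add atoms: none
Why: Saegusa–Ito oxidation: divalent palladium adds to the silyl enol ether at C8 and β-hydride elimination of a C9 hydrogen delivers the C8=C9 enone regiospecifically.

Step 9
Reactants: 15 4,4,10-trimethyl-trans-decal-8-en-7-one; 16 vinylene carbonate
Product: 17 α-face cis-fused cyclobutane carbonate photoadduct (C8–C17 and C9–C11 both α; cis carbonate on C11/C17 pointing away from ring B; C7 ketone)
Conditions: hν (350 nm, Pyrex), 16 (10 equiv), MeCN, 0 °C, degassed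
Reagents that add atoms: none
Why: Excitation of the enone (n→π*) and intersystem crossing give the triplet, which bonds through its β-carbon C9 to one alkene carbon (C11) to form a triplet 1,4-diradical (C8 and C17) that, after spin inversion, collapses to the four-membered ring, so that C9–C11 and C8–C17 are made in one operation. The closest known reaction type is the enone–alkene [2+2] photocycloaddition, for which vinylene carbonate is an established partner. The cyclobutane is closed stepwise, by intermolecular bond formation followed by 1,4-diradical recombination at C8–C17; the carbonate ring is carried in from 16 and not formed here. C9 is set by approach of the alkene anti to the axial C10 methyl (α face), C8 by ring closure to the cis-fused bicyclo[4.2.0] unit, and C11 and C17 are cis to each other because the alkene is locked in the five-membered carbonate. The step needs only chemoselectivity for the crossed adduct over enone dimerisation and photorearrangement, which the large excess of 16 should secure; the orientation question does not arise with a symmetrical alkene, and no face control is required because C11 and C17 end as CH2 and carboxyl carbons, C8 ends sp2 and C9 is reset in step 13.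

Step 10
Reactants: 17 photoadduct
Product: 18 cyclobutane triol (7α-OH; cis-11,17-diol on the α-fused cyclobutane)
Conditions: Li(s-Bu)3BH, THF, −78 °C; then NaOH (aq), H2O2, 0 → 25 °C
Reagents that add atoms: none
Why: The bulky borohydride reduces only the C7 ketone, by equatorial attack from the β face, away from the cyclobutane and its axial C9–C11 bond, to give the 7α (axial) alkoxide, and the carbonate is saponified only afterwards in the alkaline peroxide work-up, so that no free C17 alkoxide is ever β to a carbonyl group and retro-aldol opening of the four-membered ring cannot occur (chemoselective ketone reduction, then carbonate hydrolysis).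

Step 11
Reactants: 18 cyclobutane triol
Product: 20 8α,9α-bis(hydroxymethyl)-4,4,10-trimethyl-trans-decalin-7α-ol, via hydroxy dialdehyde 19 (not isolated)
Conditions: NaIO4, THF/H2O, 0 °C; then NaBH4, 0 → 25 °C
Reagents that add atoms: none
Why: Periodate glycol cleavage of the strained cis-cyclobutane-1,2-diol breaks only C11–C17, so that C8–C17 and C9–C11 made in step 9 survive as two formyl-bearing arms, and reduction in the same flask removes the dialdehyde before the C7 hydroxyl can be eliminated (oxidative diol cleavage followed by borohydride reduction).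

Step 12
Reactants: 20 triol
Product: 21 O7,O17-isopropylidene acetal of 20 (cis-fused 1,3-dioxane over C7–C8; free 9α-CH2OH)
Conditions: Me2C(OMe)2, PPTS (cat.), acetone, 25 °C
Reagents that add atoms: 2,2-dimethoxypropane, COC(C)(C)OC
Why: Thermodynamically controlled acetalisation: of the three hydroxyls only O7 and O17 are 1,3-related, so the six-membered 1,3-dioxane is formed in preference to either seven-membered alternative and the C11 hydroxyl stays free.

Step 13
Reactants: 21 acetonide alcohol
Product: 23 9β-formyl acetonide (9α-H; C11 aldehyde equatorial), via 9α-aldehyde 22 (not isolated)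
Conditions: (COCl)2, DMSO, CH2Cl2, −78 °C; Et3N, −78 → 0 °C; then DBU, 25 °C
Reagents that add atoms: none
Why: Swern oxidation gives the axial 9α-aldehyde, and enolisation by the amidine base (epimerisation α to a carbonyl group) then moves the formyl group into the equatorial 9β position, trans to the C8 arm and free of the 1,3-diaxial contact with O7, which sets C9 with its hydrogen α as in the target while C8 is still sp3.

Step 14
Reactants: 24 (S)-3-bromo-2-methylpropan-1-ol
Product: 25 (S)-[(3-bromo-2-methylpropoxy)methyl]benzene
Conditions: BnOC(=NH)CCl3, TfOH (cat.), CH2Cl2/cyclohexane, 0 → 25 °C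
Reagents that add atoms: benzyl 2,2,2-trichloroacetimidate, N=C(OCc1ccccc1)C(Cl)(Cl)Cl
Why: Acid-catalysed O-benzylation with the trichloroacetimidate avoids an alkoxide, which would cyclise the bromo alcohol to an oxetane, and does not touch the stereocentre.

Step 15
Reactants: 25 (S)-[(3-bromo-2-methylpropoxy)methyl]benzene
Product: 26 [(S)-3-(benzyloxy)-2-methylpropyl]triphenylphosphonium bromide
Conditions: PPh3, MeCN, reflux (82 °C)
Reagents that add atoms: triphenylphosphine, c1ccc(cc1)P(c1ccccc1)c1ccccc1
Why: SN2 quaternisation of triphenylphosphine by the primary bromide (phosphonium salt formation) is slowed by the β-branch but should go to completion at reflux.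

Step 16
Reactants: 23 9β-formyl acetonide; 26 phosphonium bromide
Product: 28 9β-[(1Z,3R)-4-(benzyloxy)-3-methylbut-1-en-1-yl] acetonide, via ylide 27 (not isolated)
Conditions: 26, NaN(SiMe3)2, THF, 0 °C; then 23, −78 → 25 °C
Reagents that add atoms: none
Why: Wittig olefination with a non-stabilised ylide, reactive enough for the hindered C11 aldehyde, forms C11=C12 with no other carbonyl group present; C9 is already in its stable configuration, the C13 stereocentre comes unchanged from 24, and the expected Z geometry is irrelevant because the alkene is hydrogenated next.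

Step 17
Reactants: 28 Wittig alkene
Product: 29 9β-[(3R)-4-hydroxy-3-methylbutyl] acetonide
Conditions: H2 (1 atm), Pd/C (10 %), EtOAc, 25 °C
Reagents that add atoms: none
Why: Heterogeneous hydrogenation saturates the only alkene (C11=C12) and hydrogenolyses the benzyl ether in the same operation, while the acetonide is stable under these neutral conditions.

Step 18
Reactants: 29 primary alcohol; 30 isobutyryl chloride
Product: 31 C14 isobutyrate of 29
Conditions: 30, pyridine, DMAP (cat.), CH2Cl2, 0 → 25 °C
Reagents that add atoms: none
Why: DMAP-catalysed acylation of the only free hydroxyl (primary, C14) installs the isobutyrate ester.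

Step 19
Reactants: 31 isobutyrate acetonide
Product: 32 7α,17-diol isobutyrate (8α-CH2OH; 9β side chain)
Conditions: AcOH/H2O (4:1), 40 °C
Reagents that add atoms: none
Why: Aqueous acetic acid hydrolyses the isopropylidene acetal to the 7,17-diol (acetal hydrolysis) without cleaving the ester.

Step 20
Reactants: 32 diol
Product: 35 C7=C8 enal (C17 aldehyde) isobutyrate, via hydroxy aldehyde 33 (not isolated), via mesylate 34 (not isolated)
Conditions: TEMPO (10 mol %), PhI(OAc)2, CH2Cl2, 25 °C; then Et3N, MeSO2Cl, 0 → 25 °C
Reagents that add atoms: none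
Why: The oxoammonium oxidation (TEMPO with PhI(OAc)2) is selective for the primary C17 hydroxyl over the secondary C7 hydroxyl, and mesylation of the latter then triggers E1cB elimination through the C8 enolate, helped by the antiperiplanar axial C8–H and C7–O bonds, to give the conjugated C7=C8 enal.

Step 21
Reactants: 35 enal
Product: 36 target acid CNP0323283.1
Conditions: NaClO2, NaH2PO4, 2-methyl-2-butene, t-BuOH/H2O, 25 °C
Reagents that add atoms: sodium chlorite, [Na+].[O-]Cl=O
Why: Pinnick oxidation converts the enal into the conjugated acid without moving the C7=C8 bond or touching the ester, hypochlorous acid being trapped by the alkene scavenger.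

## Compound list

1 | 2,2,6-trimethylcyclohexan-1-one (racemic) | CC1CCCC(C)(C)C1=O | starting material
2 | allyl chloroformate | C=CCOC(=O)Cl | starting material
3 | lithium 2,6,6-trimethylcyclohex-1-en-1-olate (formed in situ) | [Li+].[O-]C1=C(C)CCCC1(C)C | intermediate
4 | allyl 2,6,6-trimethylcyclohex-1-en-1-yl carbonate | C=CCOC(=O)OC1=C(C)CCCC1(C)C | intermediate
5 | (R)-2-allyl-2,6,6-trimethylcyclohexan-1-one | C=CC[C@@]1(C)CCCC(C)(C)C1=O | intermediate
6 | isopropenylboronic acid pinacol ester (4,4,5,5-tetramethyl-2-(prop-1-en-2-yl)-1,3,2-dioxaborolane) | CC(=C)B1OC(C)(C)C(C)(C)O1 | starting material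
7 | (R)-2,6,6-trimethyl-2-[(Z)-3-(4,4,5,5-tetramethyl-1,3,2-dioxaborolan-2-yl)but-2-en-1-yl]cyclohexan-1-one | C/C(B1OC(C)(C)C(C)(C)O1)=C\C[C@@]2(C)CCCC(C)(C)C2=O | intermediate
8 | (R)-2,6,6-trimethyl-2-(3-oxobutyl)cyclohexan-1-one | CC(=O)CC[C@@]1(C)CCCC(C)(C)C1=O | intermediate
9 | 5-hydroxy-4,4,10-trimethyldecalin-7-one (aldol ketol; 10β-CH3; C5 not defined; formed in situ) | O=C1CC[C@@]2(C)CCCC(C)(C)C2(O)C1 | intermediate
10 | (R)-4,4,10-trimethyldecal-5-en-7-one ((R)-4a,8,8-trimethyl-4,4a,5,6,7,8-hexahydronaphthalen-2(3H)-one) | O=C1C=C2C(C)(C)CCC[C@]2(C)CC1 | intermediate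
11 | lithium C6=C7 enolate of 12 (formed in situ) | [Li+].[O-]C1=C[C@H]2C(C)(C)CCC[C@]2(C)CC1 | intermediate
12 | 4,4,10-trimethyl-trans-decalin-7-one (5α-H; 10β-CH3; (4aR,8aS)-4a,8,8-trimethyloctahydronaphthalen-2(1H)-one) | O=C1C[C@H]2C(C)(C)CCC[C@]2(C)CC1 | intermediate
13 | lithium C7=C8 enolate of 12 (formed in situ) | [Li+].[O-]C1=CC[C@@]2(C)CCCC(C)(C)[C@@H]2C1 | intermediate
14 | 7-(trimethylsilyloxy)-4,4,10-trimethyl-trans-decal-7-ene | C[Si](C)(C)OC1=CC[C@@]2(C)CCCC(C)(C)[C@@H]2C1 | intermediate
15 | 4,4,10-trimethyl-trans-decal-8-en-7-one (5α-H; 10β-CH3; (4aR,8aS)-4a,8,8-trimethyl-4a,5,6,7,8,8a-hexahydronaphthalen-2(1H)-one) | C1=CC(=O)C[C@H]2C(C)(C)CCC[C@]12C | intermediate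
16 | vinylene carbonate (1,3-dioxol-2-one) | O=C1OC=CO1 | starting material
17 | α-face cis-fused cyclobutane carbonate photoadduct (cyclobutane C8–C17–C11–C9 on the α face; cis carbonate on C11/C17; C7 ketone) | O=C1O[C@@H]2[C@H](O1)[C@@H]3[C@H]2C(=O)C[C@H]4C(C)(C)CCC[C@]34C | intermediate
18 | cyclobutane triol (7α-OH; cis-11,17-diol) | O[C@@H]1[C@H](O)[C@@H]2[C@H]1[C@H](O)C[C@H]3C(C)(C)CCC[C@]23C | intermediate
19 | 7α-hydroxy-4,4,10-trimethyl-trans-decalin-8α,9α-dicarbaldehyde (formed in situ) | O=C[C@@H]1[C@H](C=O)[C@H](O)C[C@H]2C(C)(C)CCC[C@]12C | intermediate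
20 | 8α,9α-bis(hydroxymethyl)-4,4,10-trimethyl-trans-decalin-7α-ol | OC[C@@H]1[C@H](CO)[C@H](O)C[C@H]2C(C)(C)CCC[C@]12C | intermediate
21 | O7,O17-isopropylidene acetal of 20 (free 9α-CH2OH) | OC[C@@H]1[C@@H]2COC(C)(C)O[C@@H]2C[C@H]3C(C)(C)CCC[C@]13C | intermediate
22 | 9α-formyl acetonide (formed in situ) | O=C[C@@H]1[C@@H]2COC(C)(C)O[C@@H]2C[C@H]3C(C)(C)CCC[C@]13C | intermediate
23 | 9β-formyl acetonide (9α-H) | O=C[C@H]1[C@@H]2COC(C)(C)O[C@@H]2C[C@H]3C(C)(C)CCC[C@]13C | intermediate
24 | (S)-3-bromo-2-methylpropan-1-ol | OC[C@H](C)CBr | starting material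
25 | (S)-[(3-bromo-2-methylpropoxy)methyl]benzene | BrC[C@@H](C)COCc1ccccc1 | intermediate
26 | [(S)-3-(benzyloxy)-2-methylpropyl]triphenylphosphonium bromide | [Br-].c1ccccc1COC[C@H](C)C[P+](c2ccccc2)(c3ccccc3)c4ccccc4 | intermediate
27 | [(S)-3-(benzyloxy)-2-methylpropylidene]triphenylphosphorane (formed in situ) | c1ccccc1COC[C@H](C)C=P(c2ccccc2)(c3ccccc3)c4ccccc4 | intermediate
28 | 9β-[(1Z,3R)-4-(benzyloxy)-3-methylbut-1-en-1-yl] acetonide | c1ccccc1COC[C@H](C)/C=C\[C@H]1[C@@H]2COC(C)(C)O[C@@H]2C[C@H]3C(C)(C)CCC[C@]13C | intermediate
29 | 9β-[(3R)-4-hydroxy-3-methylbutyl] acetonide | OC[C@H](C)CC[C@H]1[C@@H]2COC(C)(C)O[C@@H]2C[C@H]3C(C)(C)CCC[C@]13C | intermediate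
30 | isobutyryl chloride (2-methylpropanoyl chloride) | CC(C)C(=O)Cl | starting material
31 | C14 isobutyrate of 29 | CC(C)C(=O)OC[C@H](C)CC[C@H]1[C@@H]2COC(C)(C)O[C@@H]2C[C@H]3C(C)(C)CCC[C@]13C | intermediate
32 | 7α,17-diol isobutyrate (8α-CH2OH; 9β chain; 13R) | CC(C)C(=O)OC[C@H](C)CC[C@H]1[C@H](CO)[C@H](O)C[C@H]2C(C)(C)CCC[C@]12C | intermediate
33 | 7α-hydroxy-8α-formyl isobutyrate (formed in situ) | CC(C)C(=O)OC[C@H](C)CC[C@H]1[C@H](C=O)[C@H](O)C[C@H]2C(C)(C)CCC[C@]12C | intermediate
34 | 7α-mesyloxy-8α-formyl isobutyrate (formed in situ) | CC(C)C(=O)OC[C@H](C)CC[C@H]1[C@H](C=O)[C@H](OS(C)(=O)=O)C[C@H]2C(C)(C)CCC[C@]12C | intermediate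
35 | C7=C8 enal (C17 aldehyde) isobutyrate | CC(C)C(=O)OC[C@H](C)CC[C@H]1C(C=O)=CC[C@H]2C(C)(C)CCC[C@]12C | intermediate
36 | CNP0323283.1 (C7=C8; C17 carboxylic acid; 9β chain with 9α-H; 5α-H; 10β-CH3; 13R; C14 isobutyrate) | CC(C)C(=O)OC[C@H](C)CC[C@H]1C(C(=O)O)=CC[C@H]2C(C)(C)CCC[C@]12C | target

## Step count and risks

Total step count: 21 (19 in the main line, 2 for the phosphonium salt). Longest linear sequence: 19 steps (steps 1–13 and 16–21).

The three steps most likely to fail:

**Step 9 (photocycloaddition).** The triplet enone may be consumed by dimerisation or photorearrangement faster than it adds to the sluggish alkene, so that conversion stalls or a mixture results. The fallback sets out from 15 and introduces the two-carbon bridge with acetylene instead (hν, acetone, −78 °C), which should give the cyclobutene-fused ketone F1 by the same α-face, cis-fused addition. Reduction with Li(s-Bu)3BH (THF, −78 °C) should give the cyclobutene 7α-ol F2. Ozonolysis with a reductive work-up (O3, CH2Cl2/MeOH, −78 °C; then NaBH4) cuts C11=C17 and comes back to the route at triol 20, by-passing 17–19.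

**Step 16 (Wittig olefination).** The ylide may act as a base toward the hindered aldehyde, enolising it at C9 instead of adding, so that 23 is returned. The fallback sets out from 23 and bromide 25 and makes C11–C12 by carbonyl addition. Bromide 25 is converted with Mg (THF) into the Grignard reagent F3, which is transmetallated with CeCl3 and added to 23 at −78 °C to give the C11 carbinol F4. Xanthate formation (NaH, CS2, MeI) gives the xanthate F5, Barton–McCombie deoxygenation (Bu3SnH, AIBN, toluene, 110 °C) gives the saturated benzyl ether F6, and hydrogenolysis (H2, Pd/C, EtOAc) comes back to the route at alcohol 29.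

**Step 3 (cross-metathesis).** Homodimerisation of 5 and decay of the ruthenium carbene may outrun the crossed metathesis with the hindered 1,1-disubstituted partner. The fallback sets out from 5: hydroboration–oxidation (9-BBN, THF; then NaOH, H2O2) gives the primary alcohol F7, and Dess–Martin oxidation gives the aldehyde F8. MeMgBr (THF, −78 °C) should add only to the aldehyde, the ring ketone being shielded by two quaternary carbons, to give the secondary carbinol F9. A second Dess–Martin oxidation comes back to the route at diketone 8.

## Further compounds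

F1 | step 9 | cyclobutene-fused ketone (C8–C17=C11–C9 bridge on the α face of 4,4,10-trimethyl-trans-decalin-7-one) | C1=C[C@@H]2[C@H]1C(=O)C[C@H]3C(C)(C)CCC[C@]23C
F2 | step 9 | cyclobutene 7α-ol | C1=C[C@@H]2[C@H]1[C@H](O)C[C@H]3C(C)(C)CCC[C@]23C
F3 | step 16 | [(S)-3-(benzyloxy)-2-methylpropyl]magnesium bromide | Br[Mg]C[C@@H](C)COCc1ccccc1
F4 | step 16 | C11 carbinol (9β-[(3R)-4-(benzyloxy)-1-hydroxy-3-methylbutyl] acetonide; C11 epimers) | c1ccccc1COC[C@H](C)CC(O)[C@H]1[C@@H]2COC(C)(C)O[C@@H]2C[C@H]3C(C)(C)CCC[C@]13C
F5 | step 16 | C11 O-alkyl S-methyl xanthate of F4 | c1ccccc1COC[C@H](C)CC(OC(=S)SC)[C@H]1[C@@H]2COC(C)(C)O[C@@H]2C[C@H]3C(C)(C)CCC[C@]13C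
F6 | step 16 | 9β-[(3R)-4-(benzyloxy)-3-methylbutyl] acetonide | c1ccccc1COC[C@H](C)CC[C@H]1[C@@H]2COC(C)(C)O[C@@H]2C[C@H]3C(C)(C)CCC[C@]13C
F7 | step 3 | (R)-2-(3-hydroxypropyl)-2,6,6-trimethylcyclohexan-1-one | OCCC[C@@]1(C)CCCC(C)(C)C1=O
F8 | step 3 | 3-[(1R)-1,3,3-trimethyl-2-oxocyclohexyl]propanal | O=CCC[C@@]1(C)CCCC(C)(C)C1=O
F9 | step 3 | (R)-2-(3-hydroxybutyl)-2,6,6-trimethylcyclohexan-1-one (carbinol epimers) | CC(O)CC[C@@]1(C)CCCC(C)(C)C1=O
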